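**Retrosynthetic overview**
1. Last bond: C1′–C2′ of the hexyl linker, made by a visible-light Ni/photoredox deoxygenative anti-Markovnikov hydroalkylation of spiroketal alkene 20 with hydroxymethyl-phthalide 9.
2. Phthalide 9: the benzene ring is built by Alder–Rickert benzannulation of ynoate 3 (from (R)-glyceraldehyde acetonide) with 1,5-dimethoxycyclohexa-1,4-diene; the lactone ring then closes.
3. Spiroketal 20: both five-membered rings close together on acid hydrolysis of the bis-adduct of acetone N,N-dimethylhydrazone with (S)-propylene oxide and epoxide 13 (from (S)-epichlorohydrin).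
4. Ring order: benzene ring, then lactone; separately both spiroketal rings in one operation; the fragments are joined last.

Assumption: the spiro carbon is a thermodynamic (acid-equilibrated) centre steered only by the two bought carbinol centres; the wanted E,E (5R) epimer 20 is drawn off by chromatography and the Z,Z (5S) epimer 19 is put back through the acid equilibration.

**Step 1**
Reactants: 1 (R)-2,2-dimethyl-1,3-dioxolane-4-carbaldehyde [(R)-glyceraldehyde acetonide]
Product: 3 methyl 3-[(4S)-2,2-dimethyl-1,3-dioxolan-4-yl]prop-2-ynoate, via (S)-4-ethynyl-2,2-dimethyl-1,3-dioxolane 2 (not isolated)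
Conditions: TMSCHN2, n-BuLi, THF, −78 °C; add 1, −78 → 0 °C; then n-BuLi, −78 °C; ClCO2Me, −78 → 0 °C
Reagents that add atoms: (trimethylsilyl)diazomethane C[Si](C)(C)C=[N+]=[N-]; methyl chloroformate COC(=O)Cl
Why: Colvin alkyne homologation (Peterson olefination, N2 loss, 1,2-H shift of the alkylidene carbene) followed by C-acylation of the lithium acetylide of 2; the bought stereocentre is not deprotonated at low temperature and changes from R to S only through CIP priorities.

**Step 2**
Reactants: 3 methyl 3-[(4S)-2,2-dimethyl-1,3-dioxolan-4-yl]prop-2-ynoate; 4 1,5-dimethoxycyclohexa-1,4-diene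
Product: 9 (3S)-3-(hydroxymethyl)-5,7-dimethoxy-2-benzofuran-1(3H)-one, via 1,3-dimethoxycyclohexa-1,3-diene 5 (not isolated), via methyl 3-[(4S)-2,2-dimethyl-1,3-dioxolan-4-yl]-1,5-dimethoxybicyclo[2.2.2]octa-2,5-diene-2-carboxylate 6 (not isolated), via methyl 2-[(4S)-2,2-dimethyl-1,3-dioxolan-4-yl]-4,6-dimethoxybenzoate 7 (not isolated), via methyl 2-[(1S)-1,2-dihydroxyethyl]-4,6-dimethoxybenzoate 8 (not isolated)
Conditions: 4 (3 equiv), dichloromaleic anhydride (1 mol%), neat, sealed tube, 120 → 190 °C; strip excess diene; TsOH·H2O (cat.), MeOH/H2O 9:1, 60 °C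
Reagents that add atoms: none
Why: Alder–Rickert sequence (in situ conjugation of 4 to 5, Diels–Alder with the nucleophilic C4 of the diene bonding to the ynoate β-carbon, retro-Diels–Alder loss of ethene to benzoate 7), then acid removes the acetonide and the benzylic hydroxyl lactonises 5-exo onto the ortho ester; the stereocentre is never touched and stays S.

**Step 3**
Reactants: 10 (S)-2-(chloromethyl)oxirane [(S)-epichlorohydrin]; 11 but-3-en-1-ylmagnesium bromide
Product: 13 (S)-2-(pent-4-en-1-yl)oxirane, via (S)-1-chlorohept-6-en-2-ol 12 (not isolated)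
Conditions: CuI (5 mol%), THF, −40 → 0 °C; then aq. NaOH, rt
Reagents that add atoms: none
Why: copper-catalysed Grignard opening at the unsubstituted epoxide carbon, then Williamson closure of the chlorohydrin; no bond to the stereocentre is broken and the CIP ranks are kept, so S stays S.

**Step 4**
Reactants: 14 acetone N,N-dimethylhydrazone; 15 (S)-2-methyloxirane [(S)-propylene oxide]; 13 (S)-2-(pent-4-en-1-yl)oxirane
Product: 20 (2S,5R,7S)-7-methyl-2-(pent-4-en-1-yl)-1,6-dioxaspiro[4.4]nonane, via (2S)-5-(2,2-dimethylhydrazinylidene)hexan-2-ol 16 (not isolated), via (2S,8S)-5-(2,2-dimethylhydrazinylidene)tridec-12-ene-2,8-diol 17 (not isolated), via (2S,8S)-2,8-dihydroxytridec-12-en-5-one 18 (not isolated), via (2S,5S,7S)-7-methyl-2-(pent-4-en-1-yl)-1,6-dioxaspiro[4.4]nonane 19 (not isolated)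
Conditions: 14, n-BuLi, THF, −78 → 0 °C; 15, −78 °C → rt; n-BuLi, −78 → 0 °C; 13, −78 °C → rt; 2 M HCl, THF, rt, to equilibrium; chromatography on Et3N-deactivated SiO2 takes 20; the 19-containing fractions go back unpurified to CSA (cat.), CH2Cl2, rt, and are chromatographed again (two cycles)
Reagents that add atoms: none
Why: two Corey–Enders azaenolate alkylations (each lithio-hydrazone opens its epoxide at CH2, the second deprotonation going to the less substituted α′-methyl), then acid hydrolysis and spontaneous spiroketalisation; C2 and C7 come unchanged from 13 and 15, and the spiro centre settles under their thermodynamic control into the Z,Z (5S, 19) and E,E (5R, 20) epimers, expected at about 1:1–2, which interconvert through the ring-opened oxocarbenium ion so that 19 is converted into 20 as 20 is drawn off.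

**Step 5**
Reactants: 9 (3S)-3-(hydroxymethyl)-5,7-dimethoxy-2-benzofuran-1(3H)-one; 20 (2S,5R,7S)-7-methyl-2-(pent-4-en-1-yl)-1,6-dioxaspiro[4.4]nonane
Product: 22 (3R)-5,7-dimethoxy-3-{6-[(2S,5R,7S)-7-methyl-1,6-dioxaspiro[4.4]nonan-2-yl]hexyl}-2-benzofuran-1(3H)-one, via (3S)-3-{[(5,7-di-tert-butyl-3-phenyl-2,3-dihydro-1,3-benzoxazol-2-yl)oxy]methyl}-5,7-dimethoxy-2-benzofuran-1(3H)-one 21 (not isolated)
Conditions: (i) 5,7-di-tert-butyl-3-phenylbenzoxazolium BF4 (1.2 equiv), pyridine, MTBE, rt, 15 min, filter; (ii) 20 (2 equiv), [Ir(dF(CF3)ppy)2(dtbbpy)]PF6 (1 mol%), NiBr2·dme/dtbbpy (10 mol%), 2,4,6-collidine (1.5 equiv), DMA/MTBE, 450 nm LEDs, rt; NaHCO3 work-up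
Reagents that add atoms: none
Why: Proposed new method: a redox-neutral deoxygenative anti-Markovnikov hydroalkylation in which the excited Ir photocatalyst oxidises adduct 21, collidine deprotonation and β-scission release the primary phthalide–CH2 radical and the benzoxazolone, the reduced photocatalyst takes Ni(II) to Ni(0), collidinium protonates this to L–Ni–H, the terminal olefin of 20 inserts to the linear alkyl–Ni, and radical capture with reductive elimination forms the C1′–C2′ bond; the closest known reaction types are the NHC-mediated deoxygenative C(sp3)–C(sp3) coupling of alcohols with alkyl bromides under Ni metallaphotoredox and the Ni–H reductive hydroalkylation of terminal olefins with alkyl iodides; no stereocentre is touched (C3 goes from S to R by CIP priority only), collidine replaces quinuclidine to avoid hydrogen abstraction at the spiroketal C–H bonds, and the buffered medium leaves the spiro centre alone.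

**Compound list**
1 | (R)-2,2-dimethyl-1,3-dioxolane-4-carbaldehyde | O=C[C@H]1COC(C)(C)O1 | starting material
2 | (S)-4-ethynyl-2,2-dimethyl-1,3-dioxolane (lithiated in situ) | C#C[C@H]1COC(C)(C)O1 | intermediate
3 | methyl 3-[(4S)-2,2-dimethyl-1,3-dioxolan-4-yl]prop-2-ynoate | COC(=O)C#C[C@H]1COC(C)(C)O1 | intermediate
4 | 1,5-dimethoxycyclohexa-1,4-diene | COC1=CCC=C(OC)C1 | starting material
5 | 1,3-dimethoxycyclohexa-1,3-diene | COC1=CC(OC)=CCC1 | intermediate
6 | methyl 3-[(4S)-2,2-dimethyl-1,3-dioxolan-4-yl]-1,5-dimethoxybicyclo[2.2.2]octa-2,5-diene-2-carboxylate (bridgehead isomers, both lead to 7) | COC(=O)C1=C([C@H]2COC(C)(C)O2)C2CCC1(OC)C=C2OC | intermediate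
7 | methyl 2-[(4S)-2,2-dimethyl-1,3-dioxolan-4-yl]-4,6-dimethoxybenzoate | COC(=O)c1c(OC)cc(OC)cc1[C@H]2COC(C)(C)O2 | intermediate
8 | methyl 2-[(1S)-1,2-dihydroxyethyl]-4,6-dimethoxybenzoate | COC(=O)c1c(OC)cc(OC)cc1[C@H](O)CO | intermediate
9 | (3S)-3-(hydroxymethyl)-5,7-dimethoxy-2-benzofuran-1(3H)-one | COc1cc(OC)c2c(c1)[C@@H](CO)OC2=O | intermediate
10 | (S)-2-(chloromethyl)oxirane | ClC[C@@H]1CO1 | starting material
11 | but-3-en-1-ylmagnesium bromide | C=CCC[Mg]Br | starting material
12 | (S)-1-chlorohept-6-en-2-ol (as magnesium alkoxide) | ClC[C@@H](O)CCCC=C | intermediate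
13 | (S)-2-(pent-4-en-1-yl)oxirane | C=CCCC[C@H]1CO1 | intermediate
14 | acetone N,N-dimethylhydrazone | CC(C)=NN(C)C | starting material
15 | (S)-2-methyloxirane | C[C@H]1CO1 | starting material
16 | (2S)-5-(2,2-dimethylhydrazinylidene)hexan-2-ol (as lithium alkoxide) | CC(=NN(C)C)CC[C@H](C)O | intermediate
17 | (2S,8S)-5-(2,2-dimethylhydrazinylidene)tridec-12-ene-2,8-diol | C[C@H](O)CCC(=NN(C)C)CC[C@@H](O)CCCC=C | intermediate
18 | (2S,8S)-2,8-dihydroxytridec-12-en-5-one | C[C@H](O)CCC(=O)CC[C@@H](O)CCCC=C | intermediate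
19 | (2S,5S,7S)-7-methyl-2-(pent-4-en-1-yl)-1,6-dioxaspiro[4.4]nonane (Z,Z spiro epimer, equilibrates with 20) | C=CCCC[C@H]1CC[C@]2(CC[C@H](C)O2)O1 | intermediate
20 | (2S,5R,7S)-7-methyl-2-(pent-4-en-1-yl)-1,6-dioxaspiro[4.4]nonane (E,E; numbered as in the target) | C=CCCC[C@H]1CC[C@@]2(CC[C@H](C)O2)O1 | intermediate
21 | (3S)-3-{[(5,7-di-tert-butyl-3-phenyl-2,3-dihydro-1,3-benzoxazol-2-yl)oxy]methyl}-5,7-dimethoxy-2-benzofuran-1(3H)-one (epimers at the aminal carbon) | COc1cc(OC)c2c(c1)[C@@H](COC3Oc4c(C(C)(C)C)cc(C(C)(C)C)cc4N3c3ccccc3)OC2=O | intermediate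
22 | (3R)-5,7-dimethoxy-3-{6-[(2S,5R,7S)-7-methyl-1,6-dioxaspiro[4.4]nonan-2-yl]hexyl}-2-benzofuran-1(3H)-one | COc1cc(OC)c2c(c1)[C@@H](CCCCCC[C@H]1CC[C@@]3(CC[C@H](C)O3)O1)OC2=O | target

**Totals**
Total steps: 5. Longest linear sequence: 3 steps (1 → 3 → 9 → 22, or 10 → 13 → 20 → 22).

**Steps most likely to fail**

Step 5 (the proposed new coupling). The Ni–H may not form or insert fast enough, so the phthalide–CH2 radical could instead be reduced to the 3-methylphthalide, dimerise or undergo a 1,2-acyloxy shift to the ring-expanded benzylic radical, and the olefin of 20 could isomerise by chain walking. The fallback sets out from 9 and 20 and comes back at 22. Alcohol 9 is converted with I2, PPh3 and imidazole (CH2Cl2, 0 °C) into (3S)-3-(iodomethyl)-5,7-dimethoxy-2-benzofuran-1(3H)-one F1. F1 is then joined to 20 by the known thermal nickel-hydride reductive hydroalkylation of terminal olefins with primary alkyl iodides (NiBr2·diglyme, nitrogen ligand, (EtO)2MeSiH, Na2CO3, DMA, rt), which gives 22 directly. This replaces the light-driven, redox-neutral alcohol activation by a halide electrophile and a stoichiometric hydrosilane.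

Step 4 (three-component spiroketal assembly and taking of the 5R epimer). The E,E/Z,Z preference of 5,5-spiroketals is small, and 19 and 20 may not separate well at this small, non-polar stage. The fallback sets out from the unseparated mixture of 19 and 20 and from 9, and comes back at 22. The mixture is coupled with 9 as in step 5, giving 22 together with its spiro epimer (3R)-5,7-dimethoxy-3-{6-[(2S,5S,7S)-7-methyl-1,6-dioxaspiro[4.4]nonan-2-yl]hexyl}-2-benzofuran-1(3H)-one F2, which arises from 19. The two are separated by semi-preparative HPLC on the polar, UV-active final compounds, and F2 is re-equilibrated (CSA cat., CH2Cl2, rt) and re-separated. The spiro centre is thus resolved at the end instead of on the fragment.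

Step 2 (Alder–Rickert at 190 °C). The hindered γ-alkoxy ynoate may polymerise or react sluggishly, and the acetonide may suffer at this temperature. The fallback sets out from 3 and comes back at 7, which then goes through the acid stage of step 2 to 9. Ynoate 3 undergoes a Diels–Alder reaction with the open-chain Brassard diene 1,3-dimethoxy-1-(trimethylsilyloxy)buta-1,3-diene (toluene, 80–110 °C) to give methyl 2-[(4S)-2,2-dimethyl-1,3-dioxolan-4-yl]-4,6-dimethoxy-6-(trimethylsilyloxy)cyclohexa-1,4-diene-1-carboxylate F3. F3 aromatises on silica/work-up by loss of methanol and the silyl group to methyl 2-[(4S)-2,2-dimethyl-1,3-dioxolan-4-yl]-6-hydroxy-4-methoxybenzoate F4. O-Methylation of F4 (MeI, K2CO3, acetone) gives 7. This is an eliminative aromatisation at about 100 °C lower temperature, with no ethene extrusion.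

**Further compounds**
F1 | step 5 | (3S)-3-(iodomethyl)-5,7-dimethoxy-2-benzofuran-1(3H)-one | COc1cc(OC)c2c(c1)[C@@H](CI)OC2=O
F2 | step 4 | (3R)-5,7-dimethoxy-3-{6-[(2S,5S,7S)-7-methyl-1,6-dioxaspiro[4.4]nonan-2-yl]hexyl}-2-benzofuran-1(3H)-one | COc1cc(OC)c2c(c1)[C@@H](CCCCCC[C@H]1CC[C@]3(CC[C@H](C)O3)O1)OC2=O
F3 | step 2 | methyl 2-[(4S)-2,2-dimethyl-1,3-dioxolan-4-yl]-4,6-dimethoxy-6-(trimethylsilyloxy)cyclohexa-1,4-diene-1-carboxylate | COC(=O)C1=C([C@H]2COC(C)(C)O2)CC(OC)=CC1(OC)O[Si](C)(C)C
F4 | step 2 | methyl 2-[(4S)-2,2-dimethyl-1,3-dioxolan-4-yl]-6-hydroxy-4-methoxybenzoate | COC(=O)c1c(O)cc(OC)cc1[C@H]2COC(C)(C)O2
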